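The data stem from a simulated flask with made-up constants, and the scatter is random.

Nothing leaves a closed flask, so ring plus substrate, in percent of the charge (the mass balance), shows at each reading how much has gone into things I cannot read.

| setting | zeta | gamma | cedar | maple | elm | alder |
|---|---|---|---|---|---|---|
| substrate | 0.44 mM | 4.5 mM | 0.60 mM | 1.2 mM | 2.5 mM | 5.0 mM |
| remark | run made earlier | run made earlier |  |  |  |  |
| time |  |  | 2.0 min | 2.0 min | 2.0 min | 2.0 min |

| run | time / s | ring / % | substrate / % |
|---|---|---|---|
| zeta | 12.0 | 50.3 | 48.5 |
| zeta | 25.0 | 76.5 | 22.8 |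
| zeta | 40.0 | 86.6 | 8.0 |
| zeta | 50.0 | 90.8 | 4.9 |
| zeta | 60.0 | 92.2 | 3.0 |
| zeta | 80.0 | 90.9 | 0.7 |
| gamma | 10.0 | 45.3 | 53.1 |
| gamma | 12.0 | 49.0 | 47.4 |
| gamma | 25.0 | 71.5 | 20.9 |
| gamma | 40.0 | 83.1 | 8.0 |
| gamma | 50.0 | 86.6 | 4.3 |
| gamma | 60.0 | 85.9 | 3.6 |
| gamma | 80.0 | 84.9 | 1.4 |

(scatter of a reading: 1 percentage point)

- "hardly changes" means that all values lie within two and a half points (for a concentration: within two and a half percent of the largest)

- amount of ring at the end, in percent of the substrate charged for cedar, maple, elm, alder, in this order
- how that number moves from the first to the last of them (falls all the way / rises all the way / hardly changes / falls, then rises / rises, then falls)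

In the zeta run the balance falls from 99.3% at 25.0 s to 91.6% at 80.0 s. In the gamma run, at the same times, it falls from 92.4% to 86.3%, which is lower than in zeta. I call the natural logarithm of that fall, divided by the time between the readings, the fade: 0.0881 min⁻¹ in zeta and 0.0745 min⁻¹ in gamma.

My first answer is the last balance itself. I then go round once more and carry it through the remaining 40.0 s of fade, which gives 86.4% for zeta and 82.1% for gamma. A sum of two readings has a scatter of 1.4 percentage points. Adding it to the zeta figure and taking it from the gamma figure gives my bracket, from 80.7% to 87.8%. Cedar's charge lies just above zeta's and alder's just above gamma's, so I expect the row to run from near the top of the bracket to near its bottom.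

The forecast gives 88%, 87%, 85% and 82%, so that the number falls all the way, and it holds that “ring itself decays slowly”. Its first point stands 0.20 points from my upper bound of 87.8%, and its last stands inside.

The flask gives 87.6%, 86.9%, 85.2% and 82.0%, and the number falls all the way, as the forecast said, with the first point at 87.6% against my upper bound of 87.8% and the last inside my bracket.

    substrate → ring (k = 0.0600 s⁻¹)
    2 substrate → open dimer (k = 0.750 L mol⁻¹ s⁻¹)
    substrate + open dimer → open trimer (k = 13.0 L mol⁻¹ s⁻¹)
    ring → over-reaction product (k = 0.00120 s⁻¹)

In cedar at 2.00 min, ring is made at 0.0422 of the rate at which it is used up, each step taken net. I put gamma's fade on alder's ring from 2.0 min to 20.0 min, and that reckons to 21.4%. At that time alder holds 22.4% of ring.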